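## Retrosynthetic overview

1. The last step is the twofold chlorination at C5/C5'. Before it, one operation builds the whole dimeric bis(vinylogous pyridone) core from a monomeric pyridyl ketone and a C4 bis-electrophile.
2. Key disconnections: both N2–CH2 bonds (dimerisation on the tether by N-alkylation) and C5–C6 in both carbocycles (C4a–C5–C6–C7–C8–C8a). This leads back to a 4-methyl-3-acylpyridinium whose acyl group is a C-acylated lactic acid held as a 2-tert-butyl-1,3-dioxolan-4-one.
3. Enabling feature: C5 is the γ-methyl carbon of the pyridine ring (on C4a, para to N2, ortho to the C8 acyl group on C8a), so N2-alkylation makes it a carbon acid (anhydrobase). C6–C7(O)(CH3)–C8 is an α-acylated lactic acid; the dioxolanone serves as activated ester (C6), masked C7–OH and stereochemical relay, and leaves as pivalaldehyde.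
4. Monomer: aldol of the dioxolanone enolate from (R)-lactic acid with a 6-dienyl-4-methylnicotinaldehyde (C7 set anti to tert-butyl), then oxidation. The aldehyde comes from Suzuki coupling of 6-chloro-4-methylnicotinaldehyde with a dienylboronate made from (S)-2-methylbutan-1-ol (C13 bought).
5. Ring order: pyridine rings bought; temporary dioxolanone rings formed in step 4; both carbocycles closed last, in the same operation that destroys the temporary rings.

Key step: step 8

Remark: the target is read as the C2-symmetric (7S,7'S,13S,13'S) all-E isomer. The 5-dechloro and enol-type intermediates with the same spatial arrangement at C7 carry the descriptor R, because the CIP priority of C6 over C8 rests on the chlorine at C5. Locants: isoquinoline numbering for the core; side chain C9–C15 outwards from C3 (methyl on C11, stereocentre C13).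

## Route

Step 1
Reactants: 1 (S)-2-methylbutan-1-ol
Product: 3 (2E,4S)-2,4-dimethylhex-2-enal, via (S)-2-methylbutanal 2 (not isolated)
Conditions: NaOCl (aq), TEMPO (cat.), KBr (cat.), NaHCO3, CH2Cl2/H2O, 0 °C; organic phase dried; then Ph3P=C(CH3)CHO, toluene, 70 °C, sealed vessel
Reagents that add atoms: 2-(triphenylphosphoranylidene)propanal, CC(C=O)=P(c1ccccc1)(c1ccccc1)c1ccccc1
Why: The nitroxyl-catalysed hypochlorite (Anelli) oxidation gives the labile α-branched aldehyde without a base able to enolise it, and the non-basic stabilised ylide converts it in a Wittig reaction into the (E)-trisubstituted enal under thermodynamic control, the stereocentre (later C13) being bought with the alcohol.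

Step 2
Reactants: 3 (2E,4S)-2,4-dimethylhex-2-enal
Product: 4 2-[(1E,3E,5S)-3,5-dimethylhepta-1,3-dien-1-yl]-4,4,5,5-tetramethyl-1,3,2-dioxaborolane
Conditions: CH2(Bpin)2, LiTMP (lithium 2,2,6,6-tetramethylpiperidide), THF, 0 °C; then 3, −78 °C → rt
Reagents that add atoms: bis(pinacolboryl)methane, CC1(C)OB(CB2OC(C)(C)C(C)(C)O2)OC1(C)C
Why: Boron-Wittig olefination, in which the α-boryl carbanion adds 1,2 to the enal and syn-elimination of the boronate oxide should give the trans vinylboronate (new C9=C10 bond E) because Bpin and the alkenyl residue avoid each other in the elimination.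

Step 3
Reactants: 4 dienyl pinacol boronate; 5 6-chloro-4-methylpyridine-3-carbaldehyde
Product: 6 6-[(1E,3E,5S)-3,5-dimethylhepta-1,3-dien-1-yl]-4-methylpyridine-3-carbaldehyde
Conditions: Pd(dppf)Cl2 (5 mol %), K3PO4, 1,4-dioxane/H2O, 80 °C
Reagents that add atoms: none
Why: Suzuki–Miyaura coupling, in which the C–Cl bond next to the ring nitrogen and para to the formyl group adds readily to zerovalent palladium and the alkenylboronate transfers the dienyl group with retention of both double-bond geometries.

Step 4
Reactants: 7 (R)-lactic acid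
Product: 8 (2R,5R)-2-tert-butyl-5-methyl-1,3-dioxolan-4-one (cis)
Conditions: pivalaldehyde, TsOH·H2O (cat.), H2SO4 (cat.), pentane, reflux (Dean–Stark); crystallisation from pentane/Et2O at −78 °C
Reagents that add atoms: pivalaldehyde, CC(C)(C)C=O
Why: Acid-catalysed acetalisation with azeotropic removal of water, in which the thermodynamically preferred cis acetal stores the lactate configuration in the new acetal centre (self-regeneration of stereocentres) and is purified by crystallisation.

Step 5
Reactants: 8 (2R,5R)-2-tert-butyl-5-methyl-1,3-dioxolan-4-one; 6 dienyl pyridine aldehyde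
Product: 10 (2R,5S)-2-tert-butyl-5-{[6-((1E,3E,5S)-3,5-dimethylhepta-1,3-dien-1-yl)-4-methylpyridin-3-yl](hydroxy)methyl}-5-methyl-1,3-dioxolan-4-one as a mixture of carbinol epimers, via lithium dioxolanone enolate 9 (not isolated)
Conditions: LiN(iPr)2, THF, −78 °C; then 6, −78 °C; aq. NH4Cl
Reagents that add atoms: none
Why: Aldol addition of the lithium enolate, whose only stereocentre is the acetal carbon, should occur on the face opposite to the tert-butyl group and so set the quaternary carbon (future C7) with methyl cis to tert-butyl, the carbinol centre being irrelevant because it is oxidised next.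

Step 6
Reactants: 10 aldol adduct
Product: 11 (2R,5S)-2-tert-butyl-5-{6-[(1E,3E,5S)-3,5-dimethylhepta-1,3-dien-1-yl]-4-methylpyridine-3-carbonyl}-5-methyl-1,3-dioxolan-4-one
Conditions: Dess–Martin periodinane, CH2Cl2, 0 °C → rt
Reagents that add atoms: none
Why: Dess–Martin oxidation of the hindered secondary pyridyl carbinol under neutral conditions should leave the diene, the acetal and the quaternary centre (no α-hydrogen) untouched.

Step 7
Reactants: 12 tetrahydrofuran
Product: 13 butane-1,4-diyl bis(trifluoromethanesulfonate)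
Conditions: Tf2O, CH2Cl2, −78 °C → rt
Reagents that add atoms: triflic anhydride, O=S(=O)(OS(=O)(=O)C(F)(F)F)C(F)(F)F
Why: Ring-opening of the cyclic ether by the sulfonic anhydride, in which O-sulfonylation gives an oxonium triflate that triflate ion opens by SN2 attack at the α-carbon, a known access to the 1,4-bis-triflate.

Step 8
Reactants: 11 pyridyl ketone (2.1 equiv); 13 butane-1,4-diyl bis(trifluoromethanesulfonate) (1 equiv)
Product: 16 5,5'-didechloro-penazaphilone I (bis-acetate), via bis-pyridinium bis(triflate) 14 (not isolated), via bis-carbinol 15 (not isolated)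
Conditions: CH2Cl2, rt → 40 °C; then MeCN, EtN(iPr)2, 0 °C → rt; then Ac2O, DMAP (cat.), 0 °C → rt
Reagents that add atoms: acetic anhydride, CC(=O)OC(C)=O
Why: Twofold Menshutkin N-alkylation of 11 by the primary bis-triflate joins two monomers on the C4 tether to give 14, in which each 4-methyl group (future C5) is para to N+ and ortho to the C8 ketone, so the amine converts it into the anhydrobase (4-methylene-1,4-dihydropyridine). The exocyclic carbon of each anhydrobase attacks the dioxolanone carbonyl (future C6) in a Dieckmann-type condensation; the tetrahedral intermediate expels the hemiacetal oxide, which loses pivalaldehyde to unmask the C7 oxygen, and a second proton loss from C5 gives the neutral N2–C3=C4–C4a=C5–C6=O vinylogous amide at the oxidation level of the target (15), whose tertiary hydroxyl is acetylated in the same flask. The closest known reaction types are the C-acylation (lateral Claisen condensation) of 4-picolinium anhydrobases by esters and the acylative ring-opening of 1,3-dioxolan-4-ones by carbon nucleophiles. Each carbocycle (C4a–C5–C6–C7–C8–C8a) is closed by a 6-exo-trig attack of C5 on C6, and the second of these closures is the last ring-forming event of the synthesis. No new stereocentre is created: C7, set in step 5, is quaternary and not a reacting centre, and the temporary acetal centre is destroyed. The step needs deprotonation at C5 rather than at the vinylogous side-chain positions (C11–CH3, C13–H) and C-acylation rather than attack of base on the lactone or the dienylpyridinium; the ortho C8 carbonyl makes C5–H the most acidic site, the intramolecular trap is made irreversible by loss of pivalaldehyde, and the hindered tertiary amine is non-nucleophilic.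

Step 9
Reactants: 16 5,5'-didechloro-penazaphilone I
Product: 17 Penazaphilone I
Conditions: NCS (2.1 equiv), MeCN, 0 °C → rt, dark
Reagents that add atoms: N-chlorosuccinimide, O=C1CCC(=O)N1Cl
Why: Electrophilic chlorination should occur at C5 and C5', the α-carbons of the vinylogous amides and the most nucleophilic carbons of the molecule, as in the known late-stage 5-halogenation of azaphilone-type chromophores, without touching any stereocentre.

## Compound list

1 | (S)-2-methylbutan-1-ol | CC[C@H](C)CO | starting material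
2 | (S)-2-methylbutanal | CC[C@H](C)C=O | intermediate
3 | (2E,4S)-2,4-dimethylhex-2-enal | CC[C@H](C)/C=C(C)/C=O | intermediate
4 | 2-[(1E,3E,5S)-3,5-dimethylhepta-1,3-dien-1-yl]-4,4,5,5-tetramethyl-1,3,2-dioxaborolane | CC[C@H](C)/C=C(C)/C=C/B1OC(C)(C)C(C)(C)O1 | intermediate
5 | 6-chloro-4-methylpyridine-3-carbaldehyde | Cc1cc(Cl)ncc1C=O | starting material
6 | 6-[(1E,3E,5S)-3,5-dimethylhepta-1,3-dien-1-yl]-4-methylpyridine-3-carbaldehyde | CC[C@H](C)/C=C(C)/C=C/c1cc(C)c(C=O)cn1 | intermediate
7 | (R)-lactic acid | C[C@@H](O)C(=O)O | starting material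
8 | (2R,5R)-2-tert-butyl-5-methyl-1,3-dioxolan-4-one (cis) | C[C@H]1O[C@@H](C(C)(C)C)OC1=O | intermediate
9 | lithium (2R)-2-tert-butyl-5-methyl-1,3-dioxol-4-olate (enolate of 8) | [Li+].CC1=C([O-])O[C@H](C(C)(C)C)O1 | intermediate
10 | (2R,5S)-2-tert-butyl-5-{[6-((1E,3E,5S)-3,5-dimethylhepta-1,3-dien-1-yl)-4-methylpyridin-3-yl](hydroxy)methyl}-5-methyl-1,3-dioxolan-4-one (both carbinol epimers) | CC[C@H](C)/C=C(C)/C=C/c1cc(C)c(cn1)C(O)[C@]2(C)O[C@@H](C(C)(C)C)OC2=O | intermediate
11 | (2R,5S)-2-tert-butyl-5-{6-[(1E,3E,5S)-3,5-dimethylhepta-1,3-dien-1-yl]-4-methylpyridine-3-carbonyl}-5-methyl-1,3-dioxolan-4-one | CC[C@H](C)/C=C(C)/C=C/c1cc(C)c(cn1)C(=O)[C@]2(C)O[C@@H](C(C)(C)C)OC2=O | intermediate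
12 | tetrahydrofuran | C1CCOC1 | starting material
13 | butane-1,4-diyl bis(trifluoromethanesulfonate) | O=S(=O)(OCCCCOS(=O)(=O)C(F)(F)F)C(F)(F)F | intermediate
14 | 1,1'-(butane-1,4-diyl)bis-pyridinium bis(trifluoromethanesulfonate) formed from two molecules of 11 (each ring: 2-dienyl, 4-methyl, 5-acyl with the (2R,5S)-dioxolanone of 11) | CC[C@H](C)/C=C(C)/C=C/c1cc(C)c(c[n+]1CCCC[n+]1cc(C(=O)[C@]2(C)O[C@@H](C(C)(C)C)OC2=O)c(C)cc1/C=C/C(C)=C/[C@@H](C)CC)C(=O)[C@]2(C)O[C@@H](C(C)(C)C)OC2=O.[O-]S(=O)(=O)C(F)(F)F.[O-]S(=O)(=O)C(F)(F)F | intermediate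
15 | 2,2'-(butane-1,4-diyl)bis{(7R)-3-[(1E,3E,5S)-3,5-dimethylhepta-1,3-dien-1-yl]-7-hydroxy-7-methylisoquinoline-6,8(2H,7H)-dione} | CC[C@H](C)/C=C(C)/C=C/C1=CC2=CC(=O)[C@@](C)(O)C(=O)C2=CN1CCCCN1C=C2C(=O)[C@](C)(O)C(=O)C=C2C=C1/C=C/C(C)=C/[C@@H](C)CC | intermediate
16 | 5,5'-didechloro-penazaphilone I, the (7R,7'R)-bis-acetate of 15 | CC[C@H](C)/C=C(C)/C=C/C1=CC2=CC(=O)[C@@](C)(OC(C)=O)C(=O)C2=CN1CCCCN1C=C2C(=O)[C@](C)(OC(C)=O)C(=O)C=C2C=C1/C=C/C(C)=C/[C@@H](C)CC | intermediate
17 | Penazaphilone I (7S,7'S,13S,13'S) | CC[C@H](C)/C=C(C)/C=C/C1=CC2=C(Cl)C(=O)[C@@](C)(OC(C)=O)C(=O)C2=CN1CCCCN1C=C2C(=O)[C@](C)(OC(C)=O)C(=O)C(Cl)=C2C=C1/C=C/C(C)=C/[C@@H](C)CC | target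

## Step count and risks

Total step count: 9. Longest linear sequence: 7 steps (steps 1, 2, 3, 5, 6, 8, 9).

Steps most likely to fail:

**Step 8.** The twofold N-alkylation of the hindered, acyl-deactivated pyridine nitrogen may stay incomplete. In the base stage, cleavage of the C7–C8 bond (retro-Claisen loss of the dioxolanone), conjugate addition to the dienylpyridinium, or deprotonation along the side chain (erosion of C13 and of the diene geometry) may compete with ring closure.

Fallback, setting out from 11 and returning at 16: the ring is closed on the neutral monomer before dimerisation. Lateral deprotonation of the 4-methyl group of 11 with LiN(SiMe3)2 in THF at −78 → 0 °C, with the same intramolecular Claisen closure on the dioxolanone and loss of pivalaldehyde, should give (7R)-3-[(1E,3E,5S)-3,5-dimethylhepta-1,3-dien-1-yl]-6,7-dihydroxy-7-methylisoquinolin-8(7H)-one F1. Exhaustive acetylation (Ac2O, Et3N, DMAP, CH2Cl2) gives the 6,7-diacetate F2, which keeps the hetero ring as a pyridine. Its nitrogen is alkylated twice with 13 (CH2Cl2, 40 °C) to the bis-isoquinolinium bis(triflate) F3. The 6-acetoxy groups of F3 are activated esters of the O-acyl-4-pyridonium type and should be cleaved selectively by NaHCO3 in MeOH at 0 °C, leaving the tertiary acetates and giving 16.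

**Step 9.** The twofold chlorination may be incomplete or non-uniform (mixtures of mono-, di- and over-chlorinated dimers), and attack at the other enaminone carbons (C4, C1) or at the dienes of the electron-rich chromophore may compete.

Fallback, setting out from 11 and returning at 17: chlorine is introduced on the monomer, where the hetero ring is an electron-poor pyridine and C5 is the only enol carbon. F1 (made from 11 as in the fallback for step 8) is treated with NCS (1 equiv, CH2Cl2, 0 °C) to give (7R)-5-chloro-3-[(1E,3E,5S)-3,5-dimethylhepta-1,3-dien-1-yl]-6,7-dihydroxy-7-methylisoquinolin-8(7H)-one F4. Acetylation (Ac2O, Et3N, DMAP) gives the diacetate F5, twofold N-alkylation with 13 gives the bis-isoquinolinium bis(triflate) F6, and selective methanolysis of the 6-acetoxy groups (NaHCO3, MeOH, 0 °C) should give 17 directly.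

**Step 2.** The boron-Wittig olefination of the α-branched enal may give poor E-selectivity, or γ-deprotonation of the enal by the boryl carbanion may erode the 4S centre.

Fallback, setting out from 3 and returning at 4: the boron is introduced by alkyne hydroboration instead of olefination. Corey–Fuchs reaction of 3 (CBr4, PPh3, CH2Cl2, 0 °C) gives (3E,5S)-1,1-dibromo-3,5-dimethylhepta-1,3-diene F7. Treatment with n-BuLi (THF, −78 °C, then water) gives (3E,5S)-3,5-dimethylhept-3-en-1-yne F8. Syn-hydroboration of F8 with pinacolborane catalysed by Cp2Zr(H)Cl should give 4 with the E-configured C9=C10 bond.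

Further compounds
F1 | step 8 | (7R)-3-[(1E,3E,5S)-3,5-dimethylhepta-1,3-dien-1-yl]-6,7-dihydroxy-7-methylisoquinolin-8(7H)-one | CC[C@H](C)/C=C(C)/C=C/c1cc2C=C(O)[C@@](C)(O)C(=O)c2cn1
F2 | step 8 | (7R)-3-[(1E,3E,5S)-3,5-dimethylhepta-1,3-dien-1-yl]-7-methyl-8-oxo-7,8-dihydroisoquinoline-6,7-diyl diacetate | CC[C@H](C)/C=C(C)/C=C/c1cc2C=C(OC(C)=O)[C@@](C)(OC(C)=O)C(=O)c2cn1
F3 | step 8 | 2,2'-(butane-1,4-diyl)bis{(7R)-6,7-diacetoxy-3-[(1E,3E,5S)-3,5-dimethylhepta-1,3-dien-1-yl]-7-methyl-8-oxo-7,8-dihydroisoquinolin-2-ium} bis(trifluoromethanesulfonate) | CC[C@H](C)/C=C(C)/C=C/c1cc2C=C(OC(C)=O)[C@@](C)(OC(C)=O)C(=O)c2c[n+]1CCCC[n+]1cc2C(=O)[C@](C)(OC(C)=O)C(OC(C)=O)=Cc2cc1/C=C/C(C)=C/[C@@H](C)CC.[O-]S(=O)(=O)C(F)(F)F.[O-]S(=O)(=O)C(F)(F)F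
F4 | step 9 | (7R)-5-chloro-3-[(1E,3E,5S)-3,5-dimethylhepta-1,3-dien-1-yl]-6,7-dihydroxy-7-methylisoquinolin-8(7H)-one | CC[C@H](C)/C=C(C)/C=C/c1cc2C(Cl)=C(O)[C@@](C)(O)C(=O)c2cn1
F5 | step 9 | (7R)-5-chloro-3-[(1E,3E,5S)-3,5-dimethylhepta-1,3-dien-1-yl]-7-methyl-8-oxo-7,8-dihydroisoquinoline-6,7-diyl diacetate | CC[C@H](C)/C=C(C)/C=C/c1cc2C(Cl)=C(OC(C)=O)[C@@](C)(OC(C)=O)C(=O)c2cn1
F6 | step 9 | 2,2'-(butane-1,4-diyl)bis{(7R)-6,7-diacetoxy-5-chloro-3-[(1E,3E,5S)-3,5-dimethylhepta-1,3-dien-1-yl]-7-methyl-8-oxo-7,8-dihydroisoquinolin-2-ium} bis(trifluoromethanesulfonate) | CC[C@H](C)/C=C(C)/C=C/c1cc2C(Cl)=C(OC(C)=O)[C@@](C)(OC(C)=O)C(=O)c2c[n+]1CCCC[n+]1cc2C(=O)[C@](C)(OC(C)=O)C(OC(C)=O)=C(Cl)c2cc1/C=C/C(C)=C/[C@@H](C)CC.[O-]S(=O)(=O)C(F)(F)F.[O-]S(=O)(=O)C(F)(F)F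
F7 | step 2 | (3E,5S)-1,1-dibromo-3,5-dimethylhepta-1,3-diene | CC[C@H](C)/C=C(C)/C=C(Br)Br
F8 | step 2 | (3E,5S)-3,5-dimethylhept-3-en-1-yne | CC[C@H](C)/C=C(C)/C#C
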